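**Retrosynthetic overview**

1. Xestin A ⇐ its racemate (separation on a chiral phase) ⇐ acid methanolysis of a 3,6-dihydro-1,2-dioxin-3-ol, which gives the thermodynamic cis ketal.
2. Dioxinol ⇐ key step: cobalt/O2 radical ring opening of a 4-substituted cyclobut-2-en-1-ol. β-Scission gives a Z-locked allyl radical, its capture of triplet O2 makes the C3–O bond, and the hemiperketal then closes by itself.
3. Cyclobutenol ⇐ 1,2-addition of a C18 dienyl Grignard reagent to 4-(methoxycarbonylmethyl)cyclobut-2-enone.
4. C18 chloride ⇐ sorbyl alcohol + 2 × 1-bromo-6-chlorohexane (two copper-catalysed sp3–sp3 couplings); cyclobutenone ⇐ cyclobutanone + methyl bromoacetate, then selenoxide dehydrogenation.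
5. Ring order: the four-membered ring is bought and sacrificed; the 1,2-dioxine is the only ring formed (step 6).

Assumption: oxygen capture by the planar C3 radical cannot be made enantioselective with any reagent known today, so the route builds the racemic cis-peroxyketal and takes the (3R,6R) enantiomer by chromatography on a chiral phase in the last step.

**Route**

Step 1
Reactants: 1 (2E,4E)-hexa-2,4-dien-1-ol (sorbyl alcohol); 2 1-bromo-6-chlorohexane
Product: 5 (2E,4E)-12-chlorododeca-2,4-diene, via sorbyl acetate 3 (not isolated), via 6-chlorohexylmagnesium bromide 4 (not isolated)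
Conditions: 1, n-BuLi, THF, −78 °C; AcCl, −78 → 0 °C; then 4 (from 2, Mg, THF, 40 °C), Li2CuCl4 (3 mol%), −20 → 0 °C
Reagents that add atoms: none
Why: Copper-catalysed sp3–sp3 allylic coupling (Kochi/Schlosser–Fouquet type): the primary dienyl acetate is displaced at C1 with both E double bonds kept, faster than the Grignard reagent adds to the acetate carbonyl or touches its own C–Cl bond; no stereocentre is formed.

Step 2
Reactants: 5 (2E,4E)-12-chlorododeca-2,4-diene; 2 1-bromo-6-chlorohexane
Product: 7 (2E,4E)-18-chlorooctadeca-2,4-diene, via dodecadienylmagnesium chloride 6 (not isolated)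
Conditions: 5, Mg, I2 (cat.), THF, reflux; then 2 (1.5 equiv), Li2CuCl4 (3 mol%), NMP, THF, 0 °C → rt
Reagents that add atoms: none
Why: Kochi coupling: with Li2CuCl4 the alkyl Grignard reagent couples at C–Br far faster than at C–Cl, so the chloride survives as the handle for step 5 and the conjugated diene is inert to Mg and to the organocopper species; no stereocentre.

Step 3
Reactants: 8 cyclobutanone; 9 methyl bromoacetate
Product: 10 methyl 2-(2-oxocyclobutyl)acetate
Conditions: LiN(SiMe3)2, THF, −78 °C; 9, DMPU, −78 → −20 °C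
Reagents that add atoms: none
Why: SN2 alkylation of the lithium enolate of cyclobutanone by a reactive α-bromo ester; the new stereocentre is racemic and is destroyed in step 6.

Step 4
Reactants: 10 methyl 2-(2-oxocyclobutyl)acetate
Product: 13 methyl 2-(4-oxocyclobut-2-en-1-yl)acetate, via phenylselanyl ketone 11 (not isolated), via selenoxide 12 (not isolated)
Conditions: LiN(iPr)2, THF, −78 °C; PhSeBr, −78 °C; then 30% H2O2, pyridine, CH2Cl2, 0 °C → rt
Reagents that add atoms: none
Why: Reich selenenylation/selenoxide syn-elimination: kinetic deprotonation takes place at the unsubstituted α-CH2 and the selenoxide eliminates below room temperature to the 4-substituted cyclobutenone, whose double bond cannot migrate because enolisation would give a cyclobutadienol; no new stereocentre.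

Step 5
Reactants: 7 (2E,4E)-18-chlorooctadeca-2,4-diene; 13 methyl 2-(4-oxocyclobut-2-en-1-yl)acetate
Product: 15 methyl 2-{4-hydroxy-4-[(14E,16E)-octadeca-14,16-dien-1-yl]cyclobut-2-en-1-yl}acetate, via octadecadienylmagnesium chloride 14 (not isolated)
Conditions: 7, Mg, I2 (cat.), THF, reflux; then 13, LaCl3·2LiCl, THF, −78 °C; AcOH quench at −78 °C
Reagents that add atoms: none
Why: Chemoselective Grignard 1,2-addition to the strained, very electrophilic enone carbonyl at −78 °C (the methyl ester is left alone, enolisation is disfavoured), with a cold acidic quench to avoid oxy-anion-accelerated electrocyclic ring opening; the carbinol centre forms unselectively, and both diastereomers converge in step 6.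

Step 6
Reactants: 15 methyl 2-{4-hydroxy-4-[(14E,16E)-octadeca-14,16-dien-1-yl]cyclobut-2-en-1-yl}acetate
Product: 18 racemic methyl 2-[(3R*,6R*)-6-methoxy-6-[(14E,16E)-octadeca-14,16-dien-1-yl]-3,6-dihydro-1,2-dioxin-3-yl]acetate, via Z-hydroperoxy enone 16 (not isolated), via dioxinol 17 (not isolated)
Conditions: Co(acac)2 (20 mol%), O2 (1 atm), CH2Cl2, 0 °C → rt, dark; then MeOH, PPTS (20 mol%), rt, 12 h
Reagents that add atoms: dioxygen, O=O; methanol, CO
Why: Proposed new method: a vinylogous extension of the known cobalt/O2 oxidative ring expansion of cyclobutanols to 1,2-dioxan-3-ols (and the manganese/O2 opening of cyclopropanols to 1,2-dioxolan-3-ols) — the trivalent cobalt alkoxide of 15 fragments by β-scission of the strained C1–C4 bond to an acyl-substituted allyl radical whose Z geometry is fixed by the four-membered ring; triplet O2 adds at the carbon remote from the carbonyl so that enone conjugation is kept (this is the C3–O bond; C3 forms racemic because the radical is planar); divalent cobalt reduces the peroxyl radical; the Z-hydroperoxy enone 16 closes at once to hemiperketal 17; PPTS/MeOH then gives, under thermodynamic control, the ketal with OMe pseudoaxial (anomeric effect) and both carbon substituents pseudoequatorial, i.e. OMe cis to CH2CO2Me, which sets C6 relative to C3 (the minor C6 epimer is re-equilibrated under the same conditions); the remote diene should be spared because the radical is generated only at the cobalt-bound tertiary alkoxide and is not a chain carrier.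

Step 7
Reactants: 18 racemic methyl 2-[(3R*,6R*)-6-methoxy-6-[(14E,16E)-octadeca-14,16-dien-1-yl]-3,6-dihydro-1,2-dioxin-3-yl]acetate
Product: 19 xestin A, methyl 2-[(3R,6R)-6-methoxy-6-[(14E,16E)-octadeca-14,16-dien-1-yl]-3,6-dihydro-1,2-dioxin-3-yl]acetate
Conditions: preparative HPLC, amylose tris(3,5-dimethylphenylcarbamate) phase, hexane/i-PrOH, rt
Reagents that add atoms: none
Why: Resolution by chromatography on a chiral stationary phase: the neutral, acid- and base-free conditions leave the peroxyketal untouched, and the (3R,6R) enantiomer is identified by the sign of its optical rotation against natural xestin A.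

**Compound list**

1 | (2E,4E)-hexa-2,4-dien-1-ol | C/C=C/C=C/CO | starting material
2 | 1-bromo-6-chlorohexane | ClCCCCCCBr | starting material
3 | (2E,4E)-hexa-2,4-dien-1-yl acetate | C/C=C/C=C/COC(C)=O | intermediate
4 | (6-chlorohexyl)magnesium bromide | ClCCCCCC[Mg]Br | intermediate
5 | (2E,4E)-12-chlorododeca-2,4-diene | C/C=C/C=C/CCCCCCCCl | intermediate
6 | [(8E,10E)-dodeca-8,10-dien-1-yl]magnesium chloride | C/C=C/C=C/CCCCCCC[Mg]Cl | intermediate
7 | (2E,4E)-18-chlorooctadeca-2,4-diene | C/C=C/C=C/CCCCCCCCCCCCCCl | intermediate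
8 | cyclobutanone | O=C1CCC1 | starting material
9 | methyl bromoacetate | COC(=O)CBr | starting material
10 | methyl 2-(2-oxocyclobutyl)acetate (racemic) | COC(=O)CC1CCC1=O | intermediate
11 | methyl 2-[2-oxo-3-(phenylselanyl)cyclobutyl]acetate (diastereomer mixture) | COC(=O)CC1CC([Se]c2ccccc2)C1=O | intermediate
12 | methyl 2-[2-oxo-3-(phenylseleninyl)cyclobutyl]acetate | COC(=O)CC1CC([Se](=O)c2ccccc2)C1=O | intermediate
13 | methyl 2-(4-oxocyclobut-2-en-1-yl)acetate (racemic) | COC(=O)CC1C=CC1=O | intermediate
14 | [(14E,16E)-octadeca-14,16-dien-1-yl]magnesium chloride | C/C=C/C=C/CCCCCCCCCCCCC[Mg]Cl | intermediate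
15 | methyl 2-{4-hydroxy-4-[(14E,16E)-octadeca-14,16-dien-1-yl]cyclobut-2-en-1-yl}acetate (racemic diastereomer mixture) | C/C=C/C=C/CCCCCCCCCCCCCC1(O)C=CC1CC(=O)OC | intermediate
16 | methyl (4Z,20E,22E)-3-hydroperoxy-6-oxotetracosa-4,20,22-trienoate (racemic) | C/C=C/C=C/CCCCCCCCCCCCCC(=O)/C=C\C(OO)CC(=O)OC | intermediate
17 | methyl 2-{6-hydroxy-6-[(14E,16E)-octadeca-14,16-dien-1-yl]-3,6-dihydro-1,2-dioxin-3-yl}acetate (racemic hemiperketal) | C/C=C/C=C/CCCCCCCCCCCCCC1(O)C=CC(CC(=O)OC)OO1 | intermediate
18 | racemic methyl 2-[(3R*,6R*)-6-methoxy-6-[(14E,16E)-octadeca-14,16-dien-1-yl]-3,6-dihydro-1,2-dioxin-3-yl]acetate (1:1 mixture of both enantiomers) | C/C=C/C=C/CCCCCCCCCCCCC[C@]1(OC)C=C[C@@H](CC(=O)OC)OO1.C/C=C/C=C/CCCCCCCCCCCCC[C@@]1(OC)C=C[C@H](CC(=O)OC)OO1 | intermediate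
19 | xestin A, methyl 2-[(3R,6R)-6-methoxy-6-[(14E,16E)-octadeca-14,16-dien-1-yl]-3,6-dihydro-1,2-dioxin-3-yl]acetate | C/C=C/C=C/CCCCCCCCCCCCC[C@]1(OC)C=C[C@@H](CC(=O)OC)OO1 | target

**Step count and risks**

Total: 7 steps. Longest linear sequence: 5 steps (1 → 2 → 5 → 6 → 7, or 3 → 4 → 5 → 6 → 7).

Most likely to fail, first: step 6. The ring expansion is untested on a cyclobutenol: the allyl radical could take up O2 next to the carbonyl, the alkoxide could open thermally instead, or the diene could co-oxidise. The fallback keeps radical O2 capture but uses an open-chain precursor; it sets out from 14 and returns at 16. Grignard reagent 14 is acylated at −78 °C under Fe(acac)3 catalysis with (2E)-penta-2,4-dienoyl chloride F1 (from (2E)-penta-2,4-dienoic acid, (COCl)2, cat. DMF), giving the cross-conjugated dienone (3E,19E,21E)-tricosa-1,3,19,21-tetraen-5-one F2. A methoxycarbonyl radical from methyl carbazate (iron phthalocyanine Fe(C32H16N8) cat., air, slow addition) adds to the terminal carbon of F2, and the delocalised radical takes up O2 at the γ-carbon to give methyl (4E,20E,22E)-3-hydroperoxy-6-oxotetracosa-4,20,22-trienoate F3. Irradiation of F3 at 350 nm in degassed MeOH/CH2Cl2 containing PPTS isomerises the enone to 16, which closes to 17 and is ketalised to 18 as before. This fallback is itself unproven chemistry.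

Second: step 4. The free cyclobutenone 13 may polymerise or add nucleophiles during the oxidative elimination. The fallback moves the elimination behind the C–C bond formation; it sets out from 11 and returns at 15. Selenide 11 is isolated (no oxidant) and treated with 14 and LaCl3·2LiCl at −78 °C to give the β-hydroxy selenide methyl 2-{2-hydroxy-2-[(14E,16E)-octadeca-14,16-dien-1-yl]-3-(phenylselanyl)cyclobutyl}acetate F4. Oxidation (H2O2, pyridine, 0 °C) gives the selenoxide methyl 2-{2-hydroxy-2-[(14E,16E)-octadeca-14,16-dien-1-yl]-3-(phenylseleninyl)cyclobutyl}acetate F5, which can only eliminate away from the fully substituted carbinol carbon and so delivers 15 directly.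

Third: step 7. A lipophilic C26 peroxide may not resolve well enough on a chiral phase at preparative scale. The fallback resolves through covalent diastereomers; it sets out from 18 and returns at 19. The methoxy group of 18 is exchanged for (S)-1-phenylethanol (PPTS, CH2Cl2, 5 Å sieves to take up MeOH). The diastereomer of the (3R) series, methyl 2-{(3R,6R)-6-[(1S)-1-phenylethoxy]-6-[(14E,16E)-octadeca-14,16-dien-1-yl]-3,6-dihydro-1,2-dioxin-3-yl}acetate F6, is separated on silica gel. MeOH/PPTS then returns it to 19, again as the thermodynamic cis ketal.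

**Further compounds**

F1 | step 6 | (2E)-penta-2,4-dienoyl chloride | C=C/C=C/C(=O)Cl
F2 | step 6 | (3E,19E,21E)-tricosa-1,3,19,21-tetraen-5-one | C/C=C/C=C/CCCCCCCCCCCCCC(=O)/C=C/C=C
F3 | step 6 | methyl (4E,20E,22E)-3-hydroperoxy-6-oxotetracosa-4,20,22-trienoate (racemic) | C/C=C/C=C/CCCCCCCCCCCCCC(=O)/C=C/C(OO)CC(=O)OC
F4 | step 4 | methyl 2-{2-hydroxy-2-[(14E,16E)-octadeca-14,16-dien-1-yl]-3-(phenylselanyl)cyclobutyl}acetate | C/C=C/C=C/CCCCCCCCCCCCCC1(O)C([Se]c2ccccc2)CC1CC(=O)OC
F5 | step 4 | methyl 2-{2-hydroxy-2-[(14E,16E)-octadeca-14,16-dien-1-yl]-3-(phenylseleninyl)cyclobutyl}acetate | C/C=C/C=C/CCCCCCCCCCCCCC1(O)C([Se](=O)c2ccccc2)CC1CC(=O)OC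
F6 | step 7 | methyl 2-{(3R,6R)-6-[(1S)-1-phenylethoxy]-6-[(14E,16E)-octadeca-14,16-dien-1-yl]-3,6-dihydro-1,2-dioxin-3-yl}acetate | C/C=C/C=C/CCCCCCCCCCCCC[C@]1(O[C@@H](C)c2ccccc2)C=C[C@@H](CC(=O)OC)OO1
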